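**Plan**
1. Retrosynthesis: the C3 O–methyl bond and the C8 ketone (kept as a dimethyl ketal) are cut first, the C4 carbonyl is traced back to a C4 methoxycarbonyl group, and the C6–aryl bond is cut as a hydroarylation of a C6=C7 alkene; C4–C5 and C1–C2 are then cut together.
2. That double cut rests on one feature: the seven-membered carbocycle C1–C7 spanned by C8 is a cyclopentadiene (C1, C7, C6, C5 around C8) joined to a three-carbon unit C2–C3–C4 oxygenated at C3, which maps onto a dienone ketal plus a 2-siloxyvinyl carbenoid.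
3. Forward: the five-membered ring comes first (Stetter/aldol cyclopentenone, then the 5,5-dimethoxycyclopentadiene 9). The carbenoid from diazo ester 12 then closes the seven-membered ring, giving the bicyclo[3.2.1]octadiene 14. The aryl group, the C4 oxygen, the C8 ketone and the O-methyl group follow.
4. Stereochemistry: C5 and C1 come from the chiral dirhodium carboxylate in the cyclopropanation, relayed by the boat Cope shift. C6 and C7 come from exo-face syn addition of aryl and hydrogen across C6=C7, which puts the aryl exo and the methyl endo (trans).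

Key step: step 8

Conventions: locants C1–C8 of the bicyclic core are those of the target in every name (C1 allyl-bearing bridgehead, C5 the other bridgehead, C8 the one-carbon bridge); exo means on the side of C8; allyl = prop-2-en-1-yl. Rh2(PTAD)4 = dirhodium tetrakis[2-(adamantan-1-yl)-2-phthalimidoacetate], a divalent rhodium carboxylate.
The enantiomer of Rh2(PTAD)4 that gives the (1R,5R) series drawn for 14 is fixed in a first screen.

**Step 1**
Reactants: 1 pent-4-enal; 2 but-3-en-2-one
Product: 3 non-8-ene-2,5-dione
Conditions: 3-benzyl-5-(2-hydroxyethyl)-4-methylthiazolium chloride (10 mol %), Et3N, EtOH, 80 °C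
Reagents that add atoms: none
Why: Stetter reaction, in which the thiazolium-derived carbene turns the aldehyde into an acyl anion equivalent that adds 1,4 to the enone, the standard entry to 1,4-diketones of the jasmone family.

**Step 2**
Reactants: 3 non-8-ene-2,5-dione
Product: 4 2-allyl-3-methylcyclopent-2-en-1-one
Conditions: 2% aq. NaOH, EtOH, reflux
Reagents that add atoms: none
Why: Intramolecular aldol condensation of the 1,4-diketone through the C6 enolate closes the five-membered ring and gives the more substituted 2,3-dialkylcyclopentenone, while the skipped allyl alkene is not acidified by the carbonyl and stays in place.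

**Step 3**
Reactants: 4 2-allyl-3-methylcyclopent-2-en-1-one
Product: 6 rac-2-allyl-3-methyl-5-(phenylselanyl)cyclopent-2-en-1-one, via lithium dienolate 5 (not isolated)
Conditions: LiN(iPr)2, THF, −78 °C; PhSeBr, −78 °C
Reagents that add atoms: phenylselenyl bromide, Br[Se]c1ccccc1
Why: Kinetic deprotonation of the enone takes place at the α′ methylene (cross-conjugated enolate) and α-selenenylation of lithium enolates is a standard reaction; the new stereocentre is racemic and disappears in step 5.

**Step 4**
Reactants: 6 rac-2-allyl-3-methyl-5-(phenylselanyl)cyclopent-2-en-1-one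
Product: 7 rac-{[3-allyl-2,2-dimethoxy-4-methylcyclopent-3-en-1-yl]selanyl}benzene
Conditions: MeOSiMe3 (3 equiv), Me3SiOTf (5 mol %), CH2Cl2, −78 to −30 °C; pyridine quench
Reagents that add atoms: methoxytrimethylsilane, CO[Si](C)(C)C
Why: Silyl triflate-catalysed ketalisation with an alkoxysilane converts enones into ketals at low temperature without moving the tetrasubstituted double bond; the acyclic dimethyl ketal is chosen because acyclic cyclopentadienone ketals dimerise much more slowly than dioxolanes.

**Step 5**
Reactants: 7 rac-{[3-allyl-2,2-dimethoxy-4-methylcyclopent-3-en-1-yl]selanyl}benzene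
Product: 9 1-allyl-5,5-dimethoxy-2-methylcyclopenta-1,3-diene, via selenoxide 8 (not isolated)
Conditions: mCPBA (1.0 equiv), CH2Cl2, −78 °C; then iPr2NH (3 equiv), −78 °C to rt; cold filtration through basic alumina, solution used at once
Reagents that add atoms: none
Why: Selenoxide syn-elimination, in which oxidation at selenium is far faster than epoxidation of either alkene, the only β-hydrogens sit on the ring CH2 so the double bond can form only there, and the amine traps the selenenic and benzoic acids that would attack the diene ketal.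

**Step 6**
Reactants: 10 methyl acetoacetate
Product: 11 methyl 2-diazo-3-oxobutanoate
Conditions: 4-acetamidobenzenesulfonyl azide, Et3N, MeCN, 0 °C to rt
Reagents that add atoms: 4-acetamidobenzenesulfonyl azide, CC(=O)Nc1ccc(cc1)S(=O)(=O)N=[N+]=[N-]
Why: Regitz diazo transfer to an active methylene compound.

**Step 7**
Reactants: 11 methyl 2-diazo-3-oxobutanoate
Product: 12 methyl 3-[(tert-butyldimethylsilyl)oxy]-2-diazobut-3-enoate
Conditions: tBuMe2SiOTf, Et3N, CH2Cl2, 0 °C
Reagents that add atoms: tert-butyldimethylsilyl trifluoromethanesulfonate, CC(C)(C)[Si](C)(C)OS(=O)(=O)C(F)(F)F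
Why: O-silylation of the α-diazo-β-keto ester, which can enolise only toward its methyl group, is the usual preparation of siloxyvinyldiazoacetates.

**Step 8**
Reactants: 9 1-allyl-5,5-dimethoxy-2-methylcyclopenta-1,3-diene; 12 methyl 3-[(tert-butyldimethylsilyl)oxy]-2-diazobut-3-enoate
Product: 14 methyl (1R,5R)-1-allyl-3-[(tert-butyldimethylsilyl)oxy]-8,8-dimethoxy-7-methylbicyclo[3.2.1]octa-3,6-diene-4-carboxylate, via cis-divinylcyclopropane 13 (not isolated)
Conditions: Rh2(PTAD)4 (1 mol %, whichever enantiomer leads to (1R,5R)-14), hexanes, −26 °C, 12 (1.5 equiv) added over 2 h to 9; then rt (40 °C if 13 persists)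
Reagents that add atoms: none
Why: The dirhodium catalyst turns 12 into a siloxyvinyl carbenoid that cyclopropanates the cis-disubstituted C5=C6 bond of 9 with the vinyl group cis to the remaining ring alkene, and the resulting cis-divinylcyclopropane 13 undergoes a Cope rearrangement through a boat transition state that forms C1–C2, keeps C4–C5 and breaks C4–C6. The closest known reaction type is the tandem cyclopropanation/Cope rearrangement (formal (4+3) cycloaddition) of siloxyvinyldiazoacetates with cyclopentadienes, pyrroles and acyclic dienes under the same catalyst. The seven-membered ring C1–C7 is closed by the [3,3]-sigmatropic shift, the three-membered ring made by carbene transfer being consumed, and the ketal carbon of the diene ends as the one-carbon bridge C8. C5 is set in the cyclopropanation by the chiral carboxylate ligands, which choose the face of the planar diene, and C1 follows because the Cope shift delivers C2 to the same face of the five-membered ring. The step needs site selection and endo placement of the vinyl group: the tetrasubstituted C1=C7 bond is inert to donor/acceptor carbenoids, the isolated allyl alkene is less nucleophilic than the conjugated diene, and the carbenoid's usual preference places the alkene substituent cis to the vinyl donor. Slow addition of 12 at low temperature keeps Diels–Alder dimerisation of 9 and carbene dimerisation down.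

**Step 9**
Reactants: 14 methyl (1R,5R)-1-allyl-3-[(tert-butyldimethylsilyl)oxy]-8,8-dimethoxy-7-methylbicyclo[3.2.1]octa-3,6-diene-4-carboxylate; 15 4-iodo-1,2-dimethoxybenzene
Product: 17 methyl (1R,5R,6R,7R)-1-allyl-6-(3,4-dimethoxyphenyl)-8,8-dimethoxy-7-methyl-3-oxobicyclo[3.2.1]octane-4-carboxylate, via silyl enol ether 16 (not isolated)
Conditions: Pd(OAc)2 (5 mol %), PPh3 (10 mol %), HCO2Na (3 equiv), Bu4NCl, DMF, 60 °C; then Bu4NF, AcOH, THF, 0 °C to rt (same pot)
Reagents that add atoms: none
Why: Reductive Heck reaction (hydroarylation), in which the arylpalladium iodide formed from 15 and zerovalent palladium adds syn across the strained C6=C7 bond from the exo face (the endo face lies in the fold under the C2–C4 bridge), aryl to the less substituted C6 and palladium to C7, and formate then replaces palladium by hydrogen with retention, so the aryl is exo and the C7 methyl endo; fluoride finally frees the β-keto ester.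

**Step 10**
Reactants: 17 methyl (1R,5R,6R,7R)-1-allyl-6-(3,4-dimethoxyphenyl)-8,8-dimethoxy-7-methyl-3-oxobicyclo[3.2.1]octane-4-carboxylate
Product: 19 methyl (1R,5R,6R,7R)-1-allyl-6-(3,4-dimethoxyphenyl)-4-hydroxy-8,8-dimethoxy-7-methyl-3-oxobicyclo[3.2.1]octane-4-carboxylate, via potassium enolate 18 (not isolated)
Conditions: KN(SiMe3)2, THF, −78 °C; 2-(phenylsulfonyl)-3-phenyloxaziridine, −78 °C; AcOH quench
Reagents that add atoms: 2-(phenylsulfonyl)-3-phenyloxaziridine, O=S(=O)(c1ccccc1)N1OC1c1ccccc1
Why: Davis oxidation of a β-keto ester enolate, in which only the doubly activated C4–H is removed, the oxaziridine transfers oxygen to C4 without touching the alkenes, and the C8 ketal blocks retro-aldol cleavage of the C4 alkoxide; the C4 configuration is immaterial because C4 becomes a carbonyl carbon.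

**Step 11**
Reactants: 19 methyl (1R,5R,6R,7R)-1-allyl-6-(3,4-dimethoxyphenyl)-4-hydroxy-8,8-dimethoxy-7-methyl-3-oxobicyclo[3.2.1]octane-4-carboxylate
Product: 20 (1R,5R,6R,7R)-1-allyl-6-(3,4-dimethoxyphenyl)-4-hydroxy-8,8-dimethoxy-7-methylbicyclo[3.2.1]octan-3-one
Conditions: LiCl, DMSO, H2O, 130 °C
Reagents that add atoms: none
Why: Krapcho dealkoxycarbonylation, in which chloride demethylates the ester by SN2 and the α-hydroxy-β-keto carboxylate loses CO2 through the enediol to give the acyloin; a positional isomer of the acyloin formed through the enediol would give the same product in step 12.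

**Step 12**
Reactants: 20 (1R,5R,6R,7R)-1-allyl-6-(3,4-dimethoxyphenyl)-4-hydroxy-8,8-dimethoxy-7-methylbicyclo[3.2.1]octan-3-one
Product: 21 (1S,5R,6R,7R)-1-allyl-6-(3,4-dimethoxyphenyl)-3-hydroxy-8,8-dimethoxy-7-methylbicyclo[3.2.1]oct-2-en-4-one
Conditions: Dess–Martin periodinane, NaHCO3, CH2Cl2, 0 °C to rt
Reagents that add atoms: none
Why: Dess–Martin oxidation of the α-hydroxy ketone gives the 3,4-dione, which can enolise only toward C2 because C5 is a bridgehead (Bredt's rule) and therefore rests as the diosphenol with the C2=C3 double bond of the target.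

**Step 13**
Reactants: 21 (1S,5R,6R,7R)-1-allyl-6-(3,4-dimethoxyphenyl)-3-hydroxy-8,8-dimethoxy-7-methylbicyclo[3.2.1]oct-2-en-4-one
Product: 22 (1S,5S,6R,7R)-1-allyl-6-(3,4-dimethoxyphenyl)-3-hydroxy-7-methylbicyclo[3.2.1]oct-2-ene-4,8-dione
Conditions: 3 M aq. HCl, THF, 45 °C
Reagents that add atoms: water, O
Why: Acid-catalysed ketal hydrolysis, placed after C4 has become a carbonyl so that no β-hydroxy ketone prone to retro-aldol cleavage is formed, and before O-methylation so that the enol ether never meets acid; the diosphenol, the aryl ethers and the allyl group tolerate aqueous acid.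

**Step 14**
Reactants: 22 (1S,5S,6R,7R)-1-allyl-6-(3,4-dimethoxyphenyl)-3-hydroxy-7-methylbicyclo[3.2.1]oct-2-ene-4,8-dione
Product: 23 kadsurenin D [(1S,5S,6R,7R)-1-allyl-6-(3,4-dimethoxyphenyl)-3-methoxy-7-methylbicyclo[3.2.1]oct-2-ene-4,8-dione]
Conditions: Me2SO4, K2CO3, acetone, rt to 40 °C
Reagents that add atoms: dimethyl sulfate, COS(=O)(=O)OC
Why: O-alkylation of a diosphenol by a hard methylating agent under carbonate conditions, with C-methylation at C2 disfavoured by the adjacent quaternary C1 and the non-nucleophilic base in acetone sparing the non-enolisable C4/C8 β-diketone from retro-Claisen cleavage.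

**Compound list**
1 | pent-4-enal | C=CCCC=O | starting material
2 | but-3-en-2-one (methyl vinyl ketone) | CC(=O)C=C | starting material
3 | non-8-ene-2,5-dione | CC(=O)CCC(=O)CCC=C | intermediate
4 | 2-allyl-3-methylcyclopent-2-en-1-one | C=CCC1=C(C)CCC1=O | intermediate
5 | lithium 5-allyl-4-methylcyclopenta-1,4-dien-1-olate (not isolated) | [Li+].[O-]C1=CCC(C)=C1CC=C | intermediate
6 | rac-2-allyl-3-methyl-5-(phenylselanyl)cyclopent-2-en-1-one | C=CCC1=C(C)CC([Se]c2ccccc2)C1=O | intermediate
7 | rac-{[3-allyl-2,2-dimethoxy-4-methylcyclopent-3-en-1-yl]selanyl}benzene | C=CCC1=C(C)CC([Se]c2ccccc2)C1(OC)OC | intermediate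
8 | selenoxide of 7 (mixture of diastereomers, not isolated) | C=CCC1=C(C)CC([Se](=O)c2ccccc2)C1(OC)OC | intermediate
9 | 1-allyl-5,5-dimethoxy-2-methylcyclopenta-1,3-diene | C=CCC1=C(C)C=CC1(OC)OC | intermediate
10 | methyl acetoacetate | COC(=O)CC(C)=O | starting material
11 | methyl 2-diazo-3-oxobutanoate | COC(=O)C(=[N+]=[N-])C(C)=O | intermediate
12 | methyl 3-[(tert-butyldimethylsilyl)oxy]-2-diazobut-3-enoate | COC(=O)C(=[N+]=[N-])C(=C)O[Si](C)(C)C(C)(C)C | intermediate
13 | methyl (1R,5R,6R)-3-allyl-6-{1-[(tert-butyldimethylsilyl)oxy]vinyl}-4,4-dimethoxy-2-methylbicyclo[3.1.0]hex-2-ene-6-carboxylate, siloxyvinyl group endo (cis to the ring alkene), ester exo (not isolated) | C=CCC1=C(C)[C@H]2[C@@H](C1(OC)OC)[C@@]2(C(=O)OC)C(=C)O[Si](C)(C)C(C)(C)C | intermediate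
14 | methyl (1R,5R)-1-allyl-3-[(tert-butyldimethylsilyl)oxy]-8,8-dimethoxy-7-methylbicyclo[3.2.1]octa-3,6-diene-4-carboxylate | C=CC[C@]12CC(O[Si](C)(C)C(C)(C)C)=C(C(=O)OC)[C@H](C1(OC)OC)C=C2C | intermediate
15 | 4-iodo-1,2-dimethoxybenzene | COc1ccc(I)cc1OC | starting material
16 | methyl (1R,5R,6R,7R)-1-allyl-3-[(tert-butyldimethylsilyl)oxy]-6-(3,4-dimethoxyphenyl)-8,8-dimethoxy-7-methylbicyclo[3.2.1]oct-3-ene-4-carboxylate, aryl exo, methyl endo (not isolated) | C=CC[C@]12CC(O[Si](C)(C)C(C)(C)C)=C(C(=O)OC)[C@H](C1(OC)OC)[C@H](c1ccc(OC)c(OC)c1)[C@H]2C | intermediate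
17 | methyl (1R,5R,6R,7R)-1-allyl-6-(3,4-dimethoxyphenyl)-8,8-dimethoxy-7-methyl-3-oxobicyclo[3.2.1]octane-4-carboxylate; C4 epimers interconvert through the enol, so C4 is left undefined | C=CC[C@]12CC(=O)C(C(=O)OC)[C@H](C1(OC)OC)[C@H](c1ccc(OC)c(OC)c1)[C@H]2C | intermediate
18 | potassium enolate of 17 (C3 enolate oxygen, C3=C4; not isolated) | [K+].C=CC[C@]12CC([O-])=C(C(=O)OC)[C@H](C1(OC)OC)[C@H](c1ccc(OC)c(OC)c1)[C@H]2C | intermediate
19 | methyl (1R,5R,6R,7R)-1-allyl-6-(3,4-dimethoxyphenyl)-4-hydroxy-8,8-dimethoxy-7-methyl-3-oxobicyclo[3.2.1]octane-4-carboxylate; C4 configuration not assigned, lost in step 12 | C=CC[C@]12CC(=O)C(O)(C(=O)OC)[C@H](C1(OC)OC)[C@H](c1ccc(OC)c(OC)c1)[C@H]2C | intermediate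
20 | (1R,5R,6R,7R)-1-allyl-6-(3,4-dimethoxyphenyl)-4-hydroxy-8,8-dimethoxy-7-methylbicyclo[3.2.1]octan-3-one; C4 configuration not assigned, lost in step 12 | C=CC[C@]12CC(=O)C(O)[C@H](C1(OC)OC)[C@H](c1ccc(OC)c(OC)c1)[C@H]2C | intermediate
21 | (1S,5R,6R,7R)-1-allyl-6-(3,4-dimethoxyphenyl)-3-hydroxy-8,8-dimethoxy-7-methylbicyclo[3.2.1]oct-2-en-4-one | C=CC[C@]12C=C(O)C(=O)[C@H](C1(OC)OC)[C@H](c1ccc(OC)c(OC)c1)[C@H]2C | intermediate
22 | (1S,5S,6R,7R)-1-allyl-6-(3,4-dimethoxyphenyl)-3-hydroxy-7-methylbicyclo[3.2.1]oct-2-ene-4,8-dione | C=CC[C@]12C=C(O)C(=O)[C@H](C1=O)[C@H](c1ccc(OC)c(OC)c1)[C@H]2C | intermediate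
23 | kadsurenin D, (1S,5S,6R,7R)-1-allyl-6-(3,4-dimethoxyphenyl)-3-methoxy-7-methylbicyclo[3.2.1]oct-2-ene-4,8-dione | C=CC[C@]12C=C(OC)C(=O)[C@H](C1=O)[C@H](c1ccc(OC)c(OC)c1)[C@H]2C | target

**Step count**
Total: 14 steps. Longest linear sequence: 12 steps (steps 1–5 and 8–14); the diazo ester branch (steps 6–7) has 2 steps.

**Steps most likely to fail**

Step 9. The tertiary alkylpalladium at C7 may lose a β-hydrogen from the C7 methyl group before formate captures it. The arylpalladium species may also insert into the allyl alkene, or approach from the endo face because one ketal methoxy group lies over the exo face. The fallback separates C–C bond formation from hydrogen delivery and sets out from 14 (with 15). A Heck arylation without a hydride donor (Pd(OAc)2, P(o-tol)3, Et3N, DMF, 80 °C) uses that same β-hydride loss on purpose and should give methyl 1-allyl-3-[(tert-butyldimethylsilyl)oxy]-6-exo-(3,4-dimethoxyphenyl)-8,8-dimethoxy-7-methylidenebicyclo[3.2.1]oct-3-ene-4-carboxylate F1. Bu4NF/AcOH in the same pot converts it into methyl 1-allyl-6-exo-(3,4-dimethoxyphenyl)-8,8-dimethoxy-7-methylidene-3-oxobicyclo[3.2.1]octane-4-carboxylate F2. A hydrogen atom transfer hydrogenation of Mukaiyama type (Mn(dpm)3, i.e. tris(2,2,6,6-tetramethylheptane-3,5-dionato)manganese, PhSiH3, tBuOOH, iPrOH, rt) then reduces the 1,1-disubstituted exocyclic alkene through a tertiary C7 radical, in preference to the monosubstituted allyl group. The second hydrogen should arrive at C7 so that the methyl ends trans to the aryl, avoiding an eclipsed cis pair on the two-carbon bridge. The fallback comes back to the route at 17.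

Step 8. The diene 9 may dimerise by Diels–Alder reaction before the carbenoid captures it. The hindered, ketal-flanked diene may also be discriminated poorly by the bulky siloxyvinyl carbenoid (low face or site selectivity, attack on the allyl group), or the Cope shift may stall because C1 becomes quaternary. The fallback uses the smaller, unsubstituted vinyl carbenoid at lower temperature and adds the C3 oxygen afterwards; it sets out from 9. Commercial methyl but-3-enoate is converted (4-acetamidobenzenesulfonyl azide, DBU, MeCN, 0 °C) into methyl 2-diazobut-3-enoate F3, which is used at once. With 9 and Rh2(DOSP)4 (dirhodium tetrakis[N-(4-dodecylbenzenesulfonyl)prolinate]; antipode chosen to furnish the (1R,5R) series) in pentane at −78 °C it should give methyl (1R,5R)-1-allyl-8,8-dimethoxy-7-methylbicyclo[3.2.1]octa-3,6-diene-4-carboxylate F4. Copper-catalysed conjugate borylation of the enoate (CuCl, NaOtBu, bis[2-(diphenylphosphino)phenyl] ether, bis(pinacolato)diboron, MeOH, THF) gives the C3 pinacol boronate F5. Oxidation with NaBO3·4H2O gives methyl 1-allyl-3-hydroxy-8,8-dimethoxy-7-methylbicyclo[3.2.1]oct-6-ene-4-carboxylate F6, and Dess–Martin oxidation gives methyl 1-allyl-8,8-dimethoxy-7-methyl-3-oxobicyclo[3.2.1]oct-6-ene-4-carboxylate F7. Silylation (tBuMe2SiOTf, Et3N) toward the more acidic C4 brings the sequence back to the route at 14.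

Step 13. Ionisation of the bridge ketal is slowed by ring strain and by the adjacent C4 carbonyl, so forcing acid may be needed. Under such conditions the C8 cation could be captured by the electron-rich aryl ring held on the same face, or acid could add to the allyl group. The fallback unmasks C8 one stage earlier, where C4 is still a carbinol carbon and milder acid should suffice; it sets out from 20. Hydrolysis (1 M aq. HCl, THF, rt) gives (1R,5R,6R,7R)-1-allyl-6-(3,4-dimethoxyphenyl)-4-hydroxy-7-methylbicyclo[3.2.1]octane-3,8-dione F8. This β-hydroxy ketone is kept away from base and oxidised directly with Dess–Martin periodinane, which brings the sequence back to the route at 22.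

**Further compounds**
F1 | step 9 | methyl 1-allyl-3-[(tert-butyldimethylsilyl)oxy]-6-exo-(3,4-dimethoxyphenyl)-8,8-dimethoxy-7-methylidenebicyclo[3.2.1]oct-3-ene-4-carboxylate | C=CC[C@]12CC(O[Si](C)(C)C(C)(C)C)=C(C(=O)OC)[C@H](C1(OC)OC)[C@H](c1ccc(OC)c(OC)c1)C2=C
F2 | step 9 | methyl 1-allyl-6-exo-(3,4-dimethoxyphenyl)-8,8-dimethoxy-7-methylidene-3-oxobicyclo[3.2.1]octane-4-carboxylate (C4 epimers) | C=CC[C@]12CC(=O)C(C(=O)OC)[C@H](C1(OC)OC)[C@H](c1ccc(OC)c(OC)c1)C2=C
F3 | step 8 | methyl 2-diazobut-3-enoate | C=CC(=[N+]=[N-])C(=O)OC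
F4 | step 8 | methyl (1R,5R)-1-allyl-8,8-dimethoxy-7-methylbicyclo[3.2.1]octa-3,6-diene-4-carboxylate | C=CC[C@]12CC=C(C(=O)OC)[C@H](C1(OC)OC)C=C2C
F5 | step 8 | methyl 1-allyl-8,8-dimethoxy-7-methyl-3-(4,4,5,5-tetramethyl-1,3,2-dioxaborolan-2-yl)bicyclo[3.2.1]oct-6-ene-4-carboxylate (C3 and C4 configurations not assigned) | C=CC[C@]12CC(B3OC(C)(C)C(C)(C)O3)C(C(=O)OC)[C@H](C1(OC)OC)C=C2C
F6 | step 8 | methyl 1-allyl-3-hydroxy-8,8-dimethoxy-7-methylbicyclo[3.2.1]oct-6-ene-4-carboxylate (C3 and C4 configurations not assigned) | C=CC[C@]12CC(O)C(C(=O)OC)[C@H](C1(OC)OC)C=C2C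
F7 | step 8 | methyl 1-allyl-8,8-dimethoxy-7-methyl-3-oxobicyclo[3.2.1]oct-6-ene-4-carboxylate (C4 epimers) | C=CC[C@]12CC(=O)C(C(=O)OC)[C@H](C1(OC)OC)C=C2C
F8 | step 13 | (1R,5R,6R,7R)-1-allyl-6-(3,4-dimethoxyphenyl)-4-hydroxy-7-methylbicyclo[3.2.1]octane-3,8-dione (C4 configuration not assigned) | C=CC[C@]12CC(=O)C(O)[C@H](C1=O)[C@H](c1ccc(OC)c(OC)c1)[C@H]2C
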